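## Retrosynthetic overview

1. Target 11 ⇐ double C‑prenylation at C‑5 of spiro trione 9, which is released in the same pot by hydroxide opening of the bridged enol ether 8.
2. 8 ⇐ anodic dearomative 6‑endo radical spirocyclisation/etherification of the alkylated acylphloroglucinol 7 (forms C‑3–C‑9' and O‑4–C‑7'; sets the spiro and C‑7' centres).
3. 7 ⇐ reductive alkylation of phlorisobutyrophenone 5 with hydroxy aldehyde 4 (C‑3–C‑1' bond).
4. 4 ⇐ amine‑catalysed intramolecular aldol of keto aldehyde 3 ⇐ mono‑ozonolysis of (S)‑limonene 1 (C‑6' bought; C‑2' and C‑3' set under its control).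
5. Ring order: cyclopentane (aldol), then spiro cyclohexane (electrolysis); the trione ring is the purchased phloroglucinol ring, dearomatised in the key step.

Assumption and labels: the enol tautomer of the task SMILES is used for naming, and (S)‑(−)‑limonene of high ee is the only source of chirality. Phloroglucinol ring: C‑1 acyl, C‑3 spiro, C‑5 gem‑diprenyl. Terpene part: C‑1' and C‑9' are the two CH2 groups on the spiro carbon, C‑2'/C‑6' the ring fusion, C‑3'/C‑7' the carbinols.

## Route

Step 1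
Reactants: 1 (S)‑(−)‑limonene
Product: 3 (3S)‑6‑oxo‑3‑(prop‑1‑en‑2‑yl)heptanal, via limonene ozonide 2 (not isolated)
Conditions: O3 (1.0 equiv, indicator‑controlled), CH2Cl2, −78 °C; then Me2S, −78 °C → rt
Reagents that add atoms: ozone, [O-][O+]=O
Why: Criegee ozonolysis, in which one equivalent of ozone takes the trisubstituted ring alkene much faster than the 1,1‑disubstituted isopropenyl group, and the stereocentre (later C‑6') is not touched.

Step 2
Reactants: 3 (3S)‑6‑oxo‑3‑(prop‑1‑en‑2‑yl)heptanal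
Product: 4 (1R,2S,5S)‑2‑hydroxy‑2‑methyl‑5‑(prop‑1‑en‑2‑yl)cyclopentane‑1‑carbaldehyde
Conditions: pyrrolidine (20 mol%), PhCO2H (20 mol%), THF/H2O 20:1, 0 °C; pH 7 buffer quench
Reagents that add atoms: none
Why: Enamine‑catalysed 5‑enolexo intramolecular aldol addition (aldehyde as donor, methyl ketone as acceptor), where reversible aldol/retro‑aldol and α‑epimerisation funnel to the most stable isomer, with the formyl group trans to both the C‑3' methyl and the C‑6' isopropenyl and cis to the hydrogen‑bonded hydroxyl, so C‑2' and C‑3' are set by the limonene‑derived C‑6'.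

Step 3
Reactants: 4 (1R,2S,5S)‑2‑hydroxy‑2‑methyl‑5‑(prop‑1‑en‑2‑yl)cyclopentane‑1‑carbaldehyde; 5 2‑methyl‑1‑(2,4,6‑trihydroxyphenyl)propan‑1‑one (2 equiv)
Product: 7 1‑[2,4,6‑trihydroxy‑3‑{[(1R,2S,5S)‑2‑hydroxy‑2‑methyl‑5‑(prop‑1‑en‑2‑yl)cyclopentyl]methyl}phenyl]‑2‑methylpropan‑1‑one, via quinone methide 6 (not isolated)
Conditions: Hantzsch ester (1.2 equiv), ethylenediammonium diacetate (10 mol%), CH2Cl2/MeOH 4:1, 25 °C
Reagents that add atoms: none
Why: Three‑component reductive alkylation (Knoevenagel condensation at a free ring position, then conjugate hydride transfer from the Hantzsch ester to quinone methide 6 with rearomatisation), fast enough to beat tautomerisation or a second arene addition, and once C‑1' is a methylene C‑2' can no longer epimerise.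

Step 4
Reactants: 7 alkylated acylphloroglucinol
Product: 8 bridged enol ether (O‑4 of the dearomatised ring bonded to C‑7'; spiro and C‑7' centres arranged as in the target)
Conditions: graphite anode, Pt cathode, undivided cell, constant current 2 mA cm−2 (2.1 F mol−1), nBu4NBF4 (0.1 M), 2,6‑lutidine (1 equiv), HFIP/CH2Cl2 1:1, 5 mM, 20 °C
Reagents that add atoms: none
Why: Proposed new method: anodic proton‑coupled oxidation gives the trioxocyclohexadienyl radical, whose alkyl‑bearing C‑3 adds 6‑endo to the CH2 terminus of the isopropenyl group through the only chair the trans‑1,2‑disubstituted cyclopentane allows, the tertiary C‑7' radical is oxidised at the anode and the cation is captured by the oxygen on the axial flank of the new spiro carbon (a dearomative carbo‑etherification not yet shown for acylphloroglucinols; closest known are Mn(OAc)3 oxidative free‑radical cyclisations of 1,3‑dicarbonyls ending in dihydrofurans and oxidative radical cyclisations of dearomatised acylphloroglucinols); the axial flank is expected to be C‑4 because O‑4 is para to the acyl group, unchelated and flanked only by H‑5 whereas O‑2 is locked in the acyl hydrogen bond, so the ring fusion fixes both the spiro centre and, by axial delivery of O‑4, the C‑7' centre, and the O‑2 regioisomer is a separable constitutional isomer.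

Step 5
Reactants: 8 bridged enol ether
Product: 11 (1S,3'S,3a'R,7'R,7a'S)‑3',4,7'‑trihydroxy‑3',7'‑dimethyl‑5,5‑bis(3‑methylbut‑2‑en‑1‑yl)‑3‑(2‑methylpropanoyl)‑1',2',3',3a',4',6',7',7a'‑octahydrospiro[cyclohex‑3‑ene‑1,5'‑indene]‑2,6‑dione, via hydroxy trione 9 (not isolated), via monoprenyl trione 10 (not isolated)
Conditions: KOH (1 M aq)/THF 1:1, 45 °C; then 0 °C, prenyl bromide (2.5 equiv), 0 °C → rt; cold NaH2PO4 work‑up
Reagents that add atoms: water (as aqueous KOH), O; 1‑bromo‑3‑methylbut‑2‑ene (prenyl bromide), CC(C)=CCBr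
Why: Hydroxide opens the cyclic vinylogous ester by addition–elimination at C‑4 (the C‑7'–O bond is untouched, so the carbinol keeps its configuration) and the trione dianion is C‑prenylated twice at C‑5, its only enolisable carbon (dearomative gem‑dialkylation as in lupulone‑type syntheses), after which C‑4 is a non‑enolisable ketone and cannot re‑close.

## Compound list

1 | (S)‑(−)‑limonene, (4S)‑1‑methyl‑4‑(prop‑1‑en‑2‑yl)cyclohex‑1‑ene | CC1=CC[C@H](CC1)C(C)=C | starting material
2 | limonene ozonide, 1‑methyl‑4‑(prop‑1‑en‑2‑yl)‑7,8,9‑trioxabicyclo[4.2.1]nonane (C‑4 as in 1, trioxolane carbons as a mixture) | CC12CC[C@H](C(C)=C)CC(O1)OO2 | intermediate (not isolated)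
3 | (3S)‑6‑oxo‑3‑(prop‑1‑en‑2‑yl)heptanal | O=CC[C@H](CCC(C)=O)C(C)=C | intermediate
4 | (1R,2S,5S)‑2‑hydroxy‑2‑methyl‑5‑(prop‑1‑en‑2‑yl)cyclopentane‑1‑carbaldehyde (OH cis to CHO, CHO trans to isopropenyl) | O=C[C@@H]1[C@H](CC[C@]1(C)O)C(C)=C | intermediate
5 | 2‑methyl‑1‑(2,4,6‑trihydroxyphenyl)propan‑1‑one (phlorisobutyrophenone) | CC(C)C(=O)c1c(O)cc(O)cc1O | starting material
6 | quinone methide, 3,5‑dihydroxy‑2‑(2‑methylpropanoyl)‑6‑{[2‑hydroxy‑2‑methyl‑5‑(prop‑1‑en‑2‑yl)cyclopentyl]methylidene}cyclohexa‑2,4‑dien‑1‑one (ring centres as in 4) | CC(C)C(=O)C1=C(O)C=C(O)C(=C[C@@H]2[C@H](CC[C@]2(C)O)C(C)=C)C1=O | intermediate (not isolated)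
7 | 1‑[2,4,6‑trihydroxy‑3‑{[(1R,2S,5S)‑2‑hydroxy‑2‑methyl‑5‑(prop‑1‑en‑2‑yl)cyclopentyl]methyl}phenyl]‑2‑methylpropan‑1‑one | CC(C)C(=O)c1c(O)cc(O)c(C[C@@H]2[C@H](CC[C@]2(C)O)C(C)=C)c1O | intermediate
8 | bridged enol ether: spiro trione 9 with its C‑4 enol oxygen bonded to C‑7' (five‑membered O‑4/C‑4/spiro C/C‑9'/C‑7' ring, 1,3‑diaxial on the new cyclohexane); trans ring fusion, 3'‑OH cis to C‑1' | C1=C4[C@@]2(C[C@@H]3[C@H](CC[C@]3(C)O)[C@](C)(O4)C2)C(O)=C(C(=O)C(C)C)C1=O | intermediate
9 | (1S,3'S,3a'R,7'R,7a'S)‑3',4,7'‑trihydroxy‑3',7'‑dimethyl‑3‑(2‑methylpropanoyl)‑1',2',3',3a',4',6',7',7a'‑octahydrospiro[cyclohex‑3‑ene‑1,5'‑indene]‑2,6‑dione | C1C(=O)[C@@]2(C[C@@H]3[C@H](CC[C@]3(C)O)[C@](C)(O)C2)C(=O)C(C(=O)C(C)C)=C1O | intermediate (not isolated)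
10 | 5‑(3‑methylbut‑2‑en‑1‑yl) derivative of 9 (drawn as the dienol) | CC(C)=CCC1=C(O)[C@@]2(C[C@@H]3[C@H](CC[C@]3(C)O)[C@](C)(O)C2)C(=O)C(C(=O)C(C)C)=C1O | intermediate (not isolated)
11 | (1S,3'S,3a'R,7'R,7a'S)‑3',4,7'‑trihydroxy‑3',7'‑dimethyl‑5,5‑bis(3‑methylbut‑2‑en‑1‑yl)‑3‑(2‑methylpropanoyl)‑1',2',3',3a',4',6',7',7a'‑octahydrospiro[cyclohex‑3‑ene‑1,5'‑indene]‑2,6‑dione | CC(C)=CCC1(CC=C(C)C)C(=O)[C@@]2(C[C@@H]3[C@H](CC[C@]3(C)O)[C@](C)(O)C2)C(=O)C(C(=O)C(C)C)=C1O | target

## Step count and risks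

Total steps: 5. Longest linear sequence: 5 (from 1).

Most likely to fail:

1. Step 4 (proposed new step). The phloroglucinol radical is aromatic‑stabilised and may dimerise instead of cyclising, and the preference for the C‑4 flank over the C‑2 flank is argued from sterics and hydrogen bonding, not demonstrated. Fallback with known chemistry, polar instead of radical, sets out from 7: buffered mCPBA (NaHCO3, CH2Cl2, 0 °C) epoxidises the only alkene to give the 2‑methyloxiranyl derivative of 7, F3, as both C‑7' epimers. K2CO3 in MeOH at 40 °C then effects dearomatising 6‑exo C‑alkylation of the phloroglucinolate C‑3 at the primary epoxide carbon. The isomer with the axial C‑7' hydroxyl syn to the C‑4 carbonyl is separated and the route is rejoined at 9, which enters the prenylation half of step 5. This costs the stereocontrol at C‑7'.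

2. Step 2. The aldol may run on to the enal or stop short of full equilibration. Fallback sets out from 3: piperidine/AcOH (cat.), toluene, 25 °C gives the aldol condensation product (R)‑2‑methyl‑5‑(prop‑1‑en‑2‑yl)cyclopent‑1‑ene‑1‑carbaldehyde F1. H2O2/NaOH in MeOH at 0 °C epoxidises it on the face opposite the isopropenyl group to 5‑methyl‑2‑(prop‑1‑en‑2‑yl)‑6‑oxabicyclo[3.1.0]hexane‑1‑carbaldehyde F2. SmI2 in THF/MeOH at −90 °C cleaves the α C–O bond, and protonation/equilibration of the enolate returns the route at 4.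

3. Step 5. Opening of the anionic vinylogous ester may be slow, O‑prenylation competes, and hot base could trigger retro‑Claisen cleavage. Fallback sets out from 8: LiOH (aq)/THF at 25 °C with cold NaH2PO4 work‑up gives isolated 9. Pd(PPh3)4 (5 mol%) and allyl methyl carbonate (2.5 equiv) in THF at 25 °C give the C‑selective Tsuji–Trost product, the 5,5‑diallyl analogue of 11, F4. Second‑generation Grubbs catalyst with excess 2‑methyl‑2‑butene in CH2Cl2 at 40 °C converts both allyl groups to prenyl groups by cross‑metathesis, rejoining at 11.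

Further compounds
F1 | step 2 | (R)‑2‑methyl‑5‑(prop‑1‑en‑2‑yl)cyclopent‑1‑ene‑1‑carbaldehyde | O=CC1=C(C)CC[C@@H]1C(C)=C
F2 | step 2 | 5‑methyl‑2‑(prop‑1‑en‑2‑yl)‑6‑oxabicyclo[3.1.0]hexane‑1‑carbaldehyde, epoxide oxygen trans to the isopropenyl group | O=C[C@@]12[C@H](CC[C@]1(C)O2)C(C)=C
F3 | step 4 | 1‑[2,4,6‑trihydroxy‑3‑{[(1R,2S,5S)‑2‑hydroxy‑2‑methyl‑5‑(2‑methyloxiran‑2‑yl)cyclopentyl]methyl}phenyl]‑2‑methylpropan‑1‑one, both epimers at the oxirane carbon | CC(C)C(=O)c1c(O)cc(O)c(C[C@@H]2[C@H](CC[C@]2(C)O)C3(C)CO3)c1O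
F4 | step 5 | 5,5‑di(prop‑2‑en‑1‑yl) analogue of 11 (stereocentres as in 11) | C=CCC1(CC=C)C(=O)[C@@]2(C[C@@H]3[C@H](CC[C@]3(C)O)[C@](C)(O)C2)C(=O)C(C(=O)C(C)C)=C1O
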